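Ring A is built rather than decorated. Its C2'(OMe)–C3'(prenyl)–C4'(OH)–C5' segment is a 2-prenylacetoacetate held at the ketene-acetal level. C6'–C1' and the three-carbon bridge come from a cross-conjugated diynone. One cycloaddition–aromatisation joins C5'–C6' and C1'–C2', closes ring A, and puts 2'-OMe, 3'-prenyl and free 4'-OH in place with no need to tell the two ring-A oxygens apart. The surviving aryl alkyne is the latent second carbonyl, and the 2'-methyl ether shuts off flavone closure. The partners are 1,1-dimethoxy-2-prenyl-3-(trimethylsilyloxy)buta-1,3-diene and 1-(4-silyloxyphenyl)penta-1,4-diyn-3-one, each made in four steps. Ynone hydration through an enaminone and desilylation finish the synthesis.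

Key step: step 9

Remark: the target has no stereocentre and no stereogenic double bond, so no enantiomer has to be chosen; the 1,3-diketone is drawn in its diketo form although it should exist largely as the chelated enol.

Step 1
Reactants: 1 5-bromo-2-methylpent-2-ene; 2 tetramethyl orthocarbonate
Product: 4 6,6,6-trimethoxy-2-methylhex-2-ene, via homoprenyl Grignard reagent 3 (not isolated)
Conditions: Mg, Et2O, reflux; then 2 (1.5 equiv), Et2O to PhMe, 80 °C; cold aq. NaHCO3 work-up, distillation from K2CO3
Reagents that add atoms: magnesium, [Mg] (kept only in intermediate 3)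
Why: Grignard alkylation of an orthocarbonate, the ortho-ester counterpart of the Bodroux–Chichibabin aldehyde synthesis, replaces one methoxy group through a magnesium-assisted trimethoxycarbenium ion, stops at 4 because the product ionises less easily than excess 2, and reaches the ortho-ester level without any acid that could add to the trisubstituted alkene.

Step 2
Reactants: 4 6,6,6-trimethoxy-2-methylhex-2-ene
Product: 5 1,1-dimethoxy-5-methylhexa-1,4-diene
Conditions: TMSOTf (1.1 equiv), i-Pr2NEt (1.4 equiv), CH2Cl2, −20 °C to rt; pentane, filtration, distillation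
Reagents that add atoms: none
Why: Silyl triflate/hindered amine elimination, the method that turns acetals into enol ethers and ortho esters into ketene acetals, ionises 4 to a dimethoxycarbenium triflate that can lose a proton only from its single α-CH2 group, while the remote alkene has no favourable ring size for attack on this weakly electrophilic cation.

Step 3
Reactants: 5 1,1-dimethoxy-5-methylhexa-1,4-diene; 6 acetyl chloride
Product: 7 3-(dimethoxymethylidene)-6-methylhept-5-en-2-one
Conditions: Et3N (1.5 equiv), Et2O, slow addition of 6, −40 °C to rt; cold aq. NaHCO3, distillation or Et3N-deactivated silica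
Reagents that add atoms: none
Why: C-Acylation of a ketene acetal with an acid chloride and a tertiary amine: the nucleophilic β-carbon of 5 takes up the acetyl group (directly or by way of ketene formed in situ) and the strongly acidified C–H between the acyl and dimethoxycarbenium centres is removed by triethylamine at low temperature faster than chloride can strip an O-methyl group.

Step 4
Reactants: 7 3-(dimethoxymethylidene)-6-methylhept-5-en-2-one
Product: 9 1,1-dimethoxy-2-(3-methylbut-2-enyl)-3-(trimethylsilyloxy)buta-1,3-diene, via lithium enolate 8 (not isolated)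
Conditions: LDA, THF, −78 °C; TMSCl, −78 °C to rt; pentane, filtration, bulb-to-bulb distillation
Reagents that add atoms: chlorotrimethylsilane, C[Si](C)(C)Cl; lithium diisopropylamide, [Li]N(C(C)C)C(C)C (lithium kept only in intermediate 8)
Why: Kinetic enolate formation and O-silylation, the standard route from 4,4-dialkoxybut-3-en-2-ones to 1,1-dialkoxy-3-silyloxybutadienes, is unambiguous because the acetyl CH3 is the only acidic position of the fully substituted push–pull enone, and the non-aqueous work-up protects both enol ether functions.

Step 5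
Reactants: 10 4-ethynylphenol
Product: 11 tert-butyl(4-ethynylphenoxy)dimethylsilane
Conditions: TBSCl, imidazole, DMF, rt
Reagents that add atoms: tert-butyldimethylsilyl chloride, CC(C)(C)[Si](C)(C)Cl
Why: Standard imidazole-promoted O-silylation masks the acidic phenol, which would otherwise quench the organometallic reagents of steps 6 and 7 and protonate diene 9 in step 9.

Step 6
Reactants: 11 tert-butyl(4-ethynylphenoxy)dimethylsilane; 12 N,N-dimethylformamide
Product: 14 3-[4-(tert-butyldimethylsilyloxy)phenyl]prop-2-ynal, via lithium acetylide 13 (not isolated)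
Conditions: n-BuLi, THF, −78 °C; 12, −78 °C to 0 °C; reverse quench into aq. KH2PO4
Reagents that add atoms: n-butyllithium, [Li]CCCC (lithium kept only in intermediate 13)
Why: Formylation of a lithium acetylide with DMF gives a stable hemiaminal alkoxide that cannot over-add, and the buffered reverse quench releases the ynal without conjugate re-addition of dimethylamine.

Step 7
Reactants: 14 3-[4-(tert-butyldimethylsilyloxy)phenyl]prop-2-ynal; 15 ethynylmagnesium bromide
Product: 16 racemic 1-[4-(tert-butyldimethylsilyloxy)phenyl]penta-1,4-diyn-3-ol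
Conditions: THF, −78 °C to 0 °C; aqueous work-up
Reagents that add atoms: none
Why: 1,2-Addition of an alkynyl Grignard reagent to a non-enolisable ynal brings in the terminal alkyne already free, so no C-silyl group has to be removed under basic or fluoride conditions that would endanger the aryl silyl ether, and the new carbinol centre is formed racemic and is erased in step 8.

Step 8
Reactants: 16 racemic 1-[4-(tert-butyldimethylsilyloxy)phenyl]penta-1,4-diyn-3-ol
Product: 17 1-[4-(tert-butyldimethylsilyloxy)phenyl]penta-1,4-diyn-3-one
Conditions: activated MnO2 (excess), CH2Cl2, rt; filtration through Celite; used at once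
Reagents that add atoms: none
Why: Manganese dioxide oxidation of a doubly propargylic alcohol is fast, neutral and needs only filtration, which suits a terminal diynone that is sensitive to base and nucleophiles.

Step 9
Reactants: 9 1,1-dimethoxy-2-(3-methylbut-2-enyl)-3-(trimethylsilyloxy)buta-1,3-diene; 17 1-[4-(tert-butyldimethylsilyloxy)phenyl]penta-1,4-diyn-3-one
Product: 20 1-[4-hydroxy-2-methoxy-3-(3-methylbut-2-enyl)phenyl]-3-[4-(tert-butyldimethylsilyloxy)phenyl]prop-2-yn-1-one, via gem-dimethoxycyclohexadiene cycloadduct 18 (not isolated), via aryl trimethylsilyl ether 19 (not isolated)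
Conditions: 9 (1.5 equiv), PhMe, 0 °C to 60 °C; then 0.1 M aq. HCl, THF, 0 °C
Reagents that add atoms: none
Why: This is the known cycloaddition–aromatisation of 1,1-dialkoxy-3-silyloxybutadienes with acetylenic carbonyl compounds, a strongly asynchronous Diels–Alder reaction that can also be read as a vinylogous Mukaiyama–Michael addition followed by ring closure, applied here to a 2-prenyl diene and a diynone. All three oxygen donors of 9 push electron density to its CH2 terminus, which bonds to the unsubstituted alkyne carbon of 17 (C5'–C6'), and the α-carbon of the resulting allenolate then closes on the dimethoxycarbenium carbon (C1'–C2'), so ring A forms as a six-membered carbocycle by [4+2] closure to give 18. 1,4-Loss of methanol from 18 (one C2' methoxy group, one C5' hydrogen) aromatises the ring to 19, and the brief dilute-acid work-up cleaves only the labile aryl trimethylsilyl ether while the tert-butyldimethylsilyl ether, the prenyl group and the second alkyne stay untouched. No stereocentre is created. Site selectivity is required and is secured by the substrate, since the HC≡C–C=O unit offers an open, strongly polarised β-carbon whereas the other triple bond is blocked by, and receives electron density from, the 4-silyloxyphenyl group, and 20, an internal ynone on an electron-rich aryl ketone, should not react again with the excess of 9. Orientation follows from the same polarisation: the carbonyl-bearing carbon ends up next to the retained methoxy carbon and opposite the silyloxy carbon, with prenyl locked between the two oxygens.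

Step 10
Reactants: 20 1-[4-hydroxy-2-methoxy-3-(3-methylbut-2-enyl)phenyl]-3-[4-(tert-butyldimethylsilyloxy)phenyl]prop-2-yn-1-one
Product: 22 1-[4-hydroxy-2-methoxy-3-(3-methylbut-2-enyl)phenyl]-3-[4-(tert-butyldimethylsilyloxy)phenyl]propane-1,3-dione, via diethylamino enaminone 21 (not isolated)
Conditions: Et2NH (5 equiv), THF, rt; evaporation; 1 M aq. HCl–THF (1:3), rt
Reagents that add atoms: water, O; diethylamine, CCNCC (kept only in intermediate 21)
Why: Aza-Michael addition of the secondary amine puts nitrogen on the aryl-bearing β-carbon of the ynone, and dilute-acid hydrolysis of the tertiary enaminone 21 then gives the 1,3-diketone regiospecifically, the 2'-methyl ether excluding chromone closure and the mild acid sparing the o-prenylphenol and the aryl silyl ether.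

Step 11
Reactants: 22 1-[4-hydroxy-2-methoxy-3-(3-methylbut-2-enyl)phenyl]-3-[4-(tert-butyldimethylsilyloxy)phenyl]propane-1,3-dione
Product: 23 1-[4-hydroxy-2-methoxy-3-(3-methylbut-2-enyl)phenyl]-3-(4-hydroxyphenyl)propane-1,3-dione
Conditions: TBAF (1.2 equiv), AcOH (1.5 equiv), THF, 0 °C
Reagents that add atoms: none
Why: Fluoride-induced cleavage of the aryl silyl ether, buffered with acetic acid so that the diketone and the phenols stay protonated and retro-Claisen cleavage is avoided, releases the achiral target.

Compound list
1 | 5-bromo-2-methylpent-2-ene | CC(C)=CCCBr | starting material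
2 | tetramethyl orthocarbonate | COC(OC)(OC)OC | starting material
3 | (4-methylpent-3-enyl)magnesium bromide | CC(C)=CCC[Mg]Br | intermediate
4 | 6,6,6-trimethoxy-2-methylhex-2-ene (trimethyl ortho-5-methylhex-4-enoate) | COC(CCC=C(C)C)(OC)OC | intermediate
5 | 1,1-dimethoxy-5-methylhexa-1,4-diene (prenylketene dimethyl acetal) | COC(OC)=CCC=C(C)C | intermediate
6 | acetyl chloride | CC(=O)Cl | starting material
7 | 3-(dimethoxymethylidene)-6-methylhept-5-en-2-one | CC(=O)C(CC=C(C)C)=C(OC)OC | intermediate
8 | lithium 3-(dimethoxymethylidene)-6-methylhepta-1,5-dien-2-olate | [Li]OC(=C)C(CC=C(C)C)=C(OC)OC | intermediate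
9 | 1,1-dimethoxy-2-(3-methylbut-2-enyl)-3-(trimethylsilyloxy)buta-1,3-diene | C=C(O[Si](C)(C)C)C(CC=C(C)C)=C(OC)OC | intermediate
10 | 4-ethynylphenol | Oc1ccc(C#C)cc1 | starting material
11 | tert-butyl(4-ethynylphenoxy)dimethylsilane | C#Cc1ccc(O[Si](C)(C)C(C)(C)C)cc1 | intermediate
12 | N,N-dimethylformamide | CN(C)C=O | starting material
13 | lithium [4-(tert-butyldimethylsilyloxy)phenyl]acetylide | [Li]C#Cc1ccc(O[Si](C)(C)C(C)(C)C)cc1 | intermediate
14 | 3-[4-(tert-butyldimethylsilyloxy)phenyl]prop-2-ynal | O=CC#Cc1ccc(O[Si](C)(C)C(C)(C)C)cc1 | intermediate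
15 | ethynylmagnesium bromide | C#C[Mg]Br | starting material
16 | 1-[4-(tert-butyldimethylsilyloxy)phenyl]penta-1,4-diyn-3-ol (racemic) | C#CC(O)C#Cc1ccc(O[Si](C)(C)C(C)(C)C)cc1 | intermediate
17 | 1-[4-(tert-butyldimethylsilyloxy)phenyl]penta-1,4-diyn-3-one | C#CC(=O)C#Cc1ccc(O[Si](C)(C)C(C)(C)C)cc1 | intermediate
18 | 1-[6,6-dimethoxy-5-(3-methylbut-2-enyl)-4-(trimethylsilyloxy)cyclohexa-1,4-dien-1-yl]-3-[4-(tert-butyldimethylsilyloxy)phenyl]prop-2-yn-1-one | COC1(OC)C(C(=O)C#Cc2ccc(O[Si](C)(C)C(C)(C)C)cc2)=CCC(O[Si](C)(C)C)=C1CC=C(C)C | intermediate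
19 | 1-[2-methoxy-3-(3-methylbut-2-enyl)-4-(trimethylsilyloxy)phenyl]-3-[4-(tert-butyldimethylsilyloxy)phenyl]prop-2-yn-1-one | COc1c(C(=O)C#Cc2ccc(O[Si](C)(C)C(C)(C)C)cc2)ccc(O[Si](C)(C)C)c1CC=C(C)C | intermediate
20 | 1-[4-hydroxy-2-methoxy-3-(3-methylbut-2-enyl)phenyl]-3-[4-(tert-butyldimethylsilyloxy)phenyl]prop-2-yn-1-one | COc1c(C(=O)C#Cc2ccc(O[Si](C)(C)C(C)(C)C)cc2)ccc(O)c1CC=C(C)C | intermediate
21 | 3-(diethylamino)-1-[4-hydroxy-2-methoxy-3-(3-methylbut-2-enyl)phenyl]-3-[4-(tert-butyldimethylsilyloxy)phenyl]prop-2-en-1-one (double-bond geometry undefined and of no consequence) | CCN(CC)C(=CC(=O)c1ccc(O)c(CC=C(C)C)c1OC)c1ccc(O[Si](C)(C)C(C)(C)C)cc1 | intermediate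
22 | 1-[4-hydroxy-2-methoxy-3-(3-methylbut-2-enyl)phenyl]-3-[4-(tert-butyldimethylsilyloxy)phenyl]propane-1,3-dione | COc1c(C(=O)CC(=O)c2ccc(O[Si](C)(C)C(C)(C)C)cc2)ccc(O)c1CC=C(C)C | intermediate
23 | 1-[4-hydroxy-2-methoxy-3-(3-methylbut-2-enyl)phenyl]-3-(4-hydroxyphenyl)propane-1,3-dione (CNP0308388.0, achiral) | COc1c(C(=O)CC(=O)c2ccc(O)cc2)ccc(O)c1CC=C(C)C | target

Total step count: 11.
Longest linear sequence: 7 steps (1–4, then 9–11; the arm 5–8, then 9–11 is equally long).

Steps most likely to fail

Step 9. The doubly activated dienophile may oligomerise or take up the methanol that is released. The first C–C bond may also form without timely closure at the crowded ketene-acetal carbon, so that material is lost on work-up. The fallback sets out from 9 and comes back to the route at 23. It keeps the ring-A construction but moves the bridge-building to enolate chemistry.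
- Diene 9 would be heated with commercial but-3-yn-2-one, a robust terminal ynone that can be used in large excess. After the same dilute-acid work-up this should give 1-[4-hydroxy-2-methoxy-3-(3-methylbut-2-enyl)phenyl]ethanone F1.
- Silylation (TBSCl, imidazole, DMF) should give 1-[4-(tert-butyldimethylsilyloxy)-2-methoxy-3-(3-methylbut-2-enyl)phenyl]ethanone F2.
- The lithium enolate of F2 (LDA, THF, −78 °C) would add to commercial 4-(tert-butyldimethylsilyloxy)benzaldehyde to give the racemic aldol 1-[4-(tert-butyldimethylsilyloxy)-2-methoxy-3-(3-methylbut-2-enyl)phenyl]-3-hydroxy-3-[4-(tert-butyldimethylsilyloxy)phenyl]propan-1-one F3.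
- Dess–Martin oxidation should give 1-[4-(tert-butyldimethylsilyloxy)-2-methoxy-3-(3-methylbut-2-enyl)phenyl]-3-[4-(tert-butyldimethylsilyloxy)phenyl]propane-1,3-dione F4.
- The buffered fluoride conditions of step 11, with doubled reagent amounts, then remove both silyl groups to give 23.

Step 3. Demethylation of the acylated dimethoxycarbenium intermediate by chloride may outrun proton loss, which drops the product to the ester oxidation level. Ketene self-condensation may also consume the acylating agent. The fallback sets out from 6 and comes back at 7. It forms the C3–prenyl bond last, by cross-coupling.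
- Acetyl chloride 6 would acylate commercial 1,1-dimethoxyethene (Et3N, Et2O), the unsubstituted case for which this acylation is established, to give 4,4-dimethoxybut-3-en-2-one F5.
- Electrophilic iodination at the nucleophilic α-carbon (NIS, CH2Cl2, 0 °C) should give 3-iodo-4,4-dimethoxybut-3-en-2-one F6.
- Stille coupling with commercial tributyl(3-methylbut-2-enyl)stannane (Pd2(dba)3, AsPh3, NMP, 50 °C) should attach the prenyl group through its unsubstituted terminus and deliver 7.

Step 2. Methyl transfer from the dimethoxycarbenium ion to the amine or to triflate may compete with deprotonation and collapse the ortho ester to the ester level. The ketene acetal may also be protonated and hydrolysed during isolation. The fallback sets out from 1 and comes back at 5. It bypasses the ortho ester altogether by olefination.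
- Bromide 1 would be oxidised with anhydrous trimethylamine N-oxide in DMSO (the N-oxide variant of the Kornblum oxidation) to 4-methylpent-3-enal F7, which is used without delay.
- In parallel, chlorodiphenylphosphine and trimethyl orthoformate should give (dimethoxymethyl)diphenylphosphine oxide F8.
- The anion of F8 (LDA, THF, −78 °C) adds to F7 to give racemic 1-(diphenylphosphoryl)-1,1-dimethoxy-5-methylhex-4-en-2-ol F9.
- Horner–Wittig elimination (KOt-Bu, THF, rt) should release ketene acetal 5 under purely basic conditions.

Further compounds
F1 | step 9 | 1-[4-hydroxy-2-methoxy-3-(3-methylbut-2-enyl)phenyl]ethanone | CC(=O)c1ccc(O)c(CC=C(C)C)c1OC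
F2 | step 9 | 1-[4-(tert-butyldimethylsilyloxy)-2-methoxy-3-(3-methylbut-2-enyl)phenyl]ethanone | CC(=O)c1ccc(O[Si](C)(C)C(C)(C)C)c(CC=C(C)C)c1OC
F3 | step 9 | 1-[4-(tert-butyldimethylsilyloxy)-2-methoxy-3-(3-methylbut-2-enyl)phenyl]-3-hydroxy-3-[4-(tert-butyldimethylsilyloxy)phenyl]propan-1-one (racemic) | COc1c(C(=O)CC(O)c2ccc(O[Si](C)(C)C(C)(C)C)cc2)ccc(O[Si](C)(C)C(C)(C)C)c1CC=C(C)C
F4 | step 9 | 1-[4-(tert-butyldimethylsilyloxy)-2-methoxy-3-(3-methylbut-2-enyl)phenyl]-3-[4-(tert-butyldimethylsilyloxy)phenyl]propane-1,3-dione | COc1c(C(=O)CC(=O)c2ccc(O[Si](C)(C)C(C)(C)C)cc2)ccc(O[Si](C)(C)C(C)(C)C)c1CC=C(C)C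
F5 | step 3 | 4,4-dimethoxybut-3-en-2-one | CC(=O)C=C(OC)OC
F6 | step 3 | 3-iodo-4,4-dimethoxybut-3-en-2-one | CC(=O)C(I)=C(OC)OC
F7 | step 2 | 4-methylpent-3-enal | CC(C)=CCC=O
F8 | step 2 | (dimethoxymethyl)diphenylphosphine oxide | COC(OC)P(=O)(c1ccccc1)c1ccccc1
F9 | step 2 | 1-(diphenylphosphoryl)-1,1-dimethoxy-5-methylhex-4-en-2-ol (racemic) | COC(OC)(C(O)CC=C(C)C)P(=O)(c1ccccc1)c1ccccc1
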